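## Analysis of the target

The target is a pentacyclic furano-diterpenoid lactone; its atoms are labelled here in the order of the SMILES string after the acetyl group: C1 (CH–OAc), C2, C3 (quaternary), C4 (lactone CH2), O5, C6 (lactone C=O), C7, C8 (=CH), C9 (CH2), C10 (CH carrying the furan), C11 (furan C-2), O12, C13, C14, C15 (furan C-3), C16 (ketone), C17 (CH2), C18 (quaternary, methyl C19), C20 (CH, methyl C21) and C22 (carbinol carbon, O23). Ring A is the cyclohexane C1–C2–C3–C22–C18–C20, ring B the cyclohexene C3–C7=C8–C9–C10–C22, ring C the cycloheptanone C10–C11–C15–C16–C17–C18–C22 fused to the furan, and a γ-lactone (C3–C4–O5–C6–C7) is fused to ring B with its carbonyl conjugated to C7=C8. There are six stereocentres, C1 (R), C3 (S), C10 (R), C18 (S), C20 (S) and C22 (S), three of them (C18, C22, C3) contiguous and fully substituted. Rings A and B are trans-fused with O23 anti to C4, rings B and C are trans-fused with the furan on C10 cis to O23, and on the ring A chair the acetoxy group is axial and syn to the axial C19 methyl and C4 methylene while the C21 methyl is equatorial. The furan (acid, oxidants), the tertiary alcohol next to the furylic C10–H (dehydration, and lactol formation with any aldehyde at C16), the acetate and the enoate (conjugate addition, alkene migration) limit what can be done late. The hard part is C22: a tertiary carbinol between two quaternary carbons whose hydroxyl must be anti to the lactone methylene, the opposite of what addition to a C22 ketone should give, in a ring system that forces the lactone methylene pseudo-axial on ring B. The strategy rests on ring B: C22, C10, C9 and C8 are the four carbons of a 2-alkylfuran and O23 is its oxygen, while C3 and C7 are the β- and α-carbons of a butenolide, so ring B with its oxygen pattern is what a furan–butenolide cycloaddition leaves after β-elimination of the oxygen bridge.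

## Retrosynthetic reasoning

Acetate and ring C. The acetate is removed first (36 to 35) because it would not survive an organometallic ring closure. Ring C is then cut at C15–C16 to give 33, in which C15 carries iodine and C16 is the carbonyl of a γ-lactone on O23. This bond is chosen because O23 and C16 are 1,4-related: an aldehyde at C16 would sit as a lactol on the tertiary hydroxyl and over-oxidise. The lactone is both the protecting group of O23 and the acyl donor, so the forward step needs only halogen–metal exchange and attack on a carbonyl held within reach.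

C1. The axial alcohol of 33 is traced through ketone 32 to its equatorial epimer 31 and the silyl ether 30. C1 is carried as the S epimer because the key step needs it equatorial. It is corrected once ring B exists, when the axial face of C1 is blocked by C19 and C4 and hydride must enter equatorially.

C10–C11. Cutting the bond between ring B and the furan in 30 gives the diene bis-lactone 26 and 3-iodofuran 27. The forward reaction is a 1,6-addition of metalated 27 to the dienoate terminus C10 and return of the alkene to C7=C8. It must prefer C10 over C8 and the O23 face over the face of C19 and C4.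

Key disconnection. In 26 the lactone on O23 is opened to hydroxy ester 25, the C7=C8 alkene and the C22–O23 bond are reconnected to the oxygen bridge of 24, and C22–C3 and C8–C7 are cut to the furan butenolide 23. No other cut traces two rings, the bond between two fully substituted carbons and the anti relationship of O23 and C4 to one flat precursor. The forward reaction must beat the poor equilibrium of furan cycloadditions. The ring-opened diene is itself strained and could reclose, so C16 is carried as an ester that captures O23 as soon as it is freed.

Butenolide. 23 is cut at the C3=C7 alkene (ring-closing metathesis of acrylate 22, from alcohol 20 and 21) and at C1–C2 (allylation of aldehyde 16 with allylsilane 17, through 18 and 19). The butenolide is built after the C1–C2 bond because an allylmetal nucleophile carrying a preformed butenolide should add with allylic transposition at the lactone α-carbon. The 2-substituted allylsilane gives the linear connection, and Felkin–Anh control sets C1.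

Differentiation of the two ends. Aldehyde 16 comes from Weinreb amide 15, whose ester arm is made from the vinyl group of 10 by hydroboration and oxidation (12, 14). The amide holds C1 at the acid level while C16 is raised to the ester.

C18–C20. Acid 8 is cut at C18–C20 by an Ireland–Claisen transform to propanoate 6 of allylic alcohol 4, made from 1 and 2 through 3 and acylated with 5. This one bond formation creates the quaternary carbon and its neighbour with defined relative and absolute configuration from an achiral ester.

## Alternatives that were turned down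

Alternative 1: Ring B and the lactone are disconnected together at C3–C7 and C8–C9, back to the tricyclic dienyl propiolate A1. In the forward step the propiolate on the C4 oxygen adds across the diene C9=C10–C22=C3, held s-cis by rings A and C, to give the cyclohexa-1,4-diene lactone A2. In its favour: rings A and C, the furan and the ring A stereocentres are complete beforehand, no furan is consumed, the alkyne cycloaddition is not reversible, and the ester tether delivers C7 to C3. Against it: A2 has neither O23 nor the C10 hydrogen. The tetrasubstituted C10=C22 alkene between C18 and C3 would need an anti hydration (oxygen on C22 anti to C4) in the presence of a furan, an enoate and a 3-acylfuran, and A1 is an acid-sensitive 2-furyl diene that is long to make. Alternative 1 is stronger in the thermodynamics of its key step and in convergence; the chosen route offers instead the C22 carbinol with the correct sense relative to C3 as a direct result of the cycloaddition.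

Alternative 2: Ring A is disconnected at C20–C21 and C18–C17. In the forward step lithium dimethylcuprate A4 adds to enone A3 anti to the silyloxy group and the enolate is alkylated by allylic bromide A5 anti to the new methyl, giving cyclohexanone A6. In its favour: C18, C20 and C1 are set in one flask by well-understood anti/anti control and the second furan is joined convergently; on this triad it is shorter than the Claisen–allylation sequence used here. Against it: in A6, C22 is a ketone and C3 an unsubstituted methylene. C3 must still become quaternary, ring B must be annulated, and O23 must arise by adding a carbon nucleophile to a ketone between two quaternary carbons, which should place the hydroxyl syn to C4. The 1,1-disubstituted alkene must also be cleaved next to a furan. The chosen strategy spends more steps on the triad but makes ring B, C3 and C22 in one step with O23 correctly placed.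

Alternative 3: Both bonds to C16 are disconnected, with C16 supplied by carbon monoxide A8. In the forward step the neopentyl iodide A7 is converted to its alkylzinc iodide and a zerovalent palladium catalyst under A8 couples it with the 3-bromofuran to close ring C, giving A9, the trimethylsilyl ether of the target. In its favour: ring C and the ketone arrive in one step at the right oxidation level, the zinc reagent has no β-hydrogen, and the conditions spare lactone and acetate. Against it: A7 already contains everything that is difficult. Zinc insertion into a neopentyl iodide is slow, the acylpalladium must close a seven-membered ring faster than direct coupling without CO, and extra steps are needed for the iodide and for silylating the hindered O23. As a ring C closure it is as short as the lactone acylation used here and milder toward esters, so on that point it is at least as strong. The chosen route offers instead an acyl donor that forms without extra steps in the key step and protects O23, and a way to build the core that alternative 3 presupposes.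

Key step: step 15

Assumption: the (R,R)-diazaborolidine is taken to favour the (2S,3S)-acid 8; should it favour the enantiomer, the (S,S)-reagent is used and nothing else changes.

## Route

Step 1
Reactants: 1 2-acetylfuran; 2 triethyl phosphonoacetate
Product: 3 ethyl (E)-3-(furan-2-yl)but-2-enoate
Conditions: NaH, THF, 0 °C → 65 °C
Reagents that add atoms: none
Why: Horner–Wadsworth–Emmons olefination of an aryl methyl ketone; the E isomer (furan trans to the ester) should predominate and is freed from the Z isomer by chromatography.

Step 2
Reactants: 3 ethyl (E)-3-(furan-2-yl)but-2-enoate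
Product: 4 (E)-3-(furan-2-yl)but-2-en-1-ol
Conditions: i-Bu2AlH, CH2Cl2, −78 °C
Reagents that add atoms: none
Why: 1,2-reduction of the conjugated ester by the aluminium hydride; the alkene geometry is not touched.

Step 3
Reactants: 4 (E)-3-(furan-2-yl)but-2-en-1-ol; 5 propanoyl chloride
Product: 6 (E)-3-(furan-2-yl)but-2-en-1-yl propanoate
Conditions: Et3N, DMAP (cat.), CH2Cl2, 0 °C
Reagents that add atoms: none
Why: O-acylation of a primary allylic alcohol under buffered conditions that spare the acid-sensitive furyl allyl system.

Step 4
Reactants: 6 (E)-3-(furan-2-yl)but-2-en-1-yl propanoate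
Product: 8 (2S,3S)-3-(furan-2-yl)-2,3-dimethylpent-4-enoic acid, via boron ketene acetal 7 (not isolated)
Conditions: (4R,5R)-2-bromo-4,5-diphenyl-1,3-bis{[3,5-bis(trifluoromethyl)phenyl]sulfonyl}-1,3,2-diazaborolidine, Et3N, toluene–hexane, −78 °C, then −20 °C; H2O
Reagents that add atoms: none
Why: Enantioselective Ireland–Claisen rearrangement through a chiral boron enolate; Et3N in a non-polar medium should give the enolate with methyl cis to the allyloxy oxygen, and a chair transition state with the furan equatorial and that methyl axial gives the 2S*,3S* relationship across the new C18–C20 bond, while the C2-symmetric diazaborolidine selects the enolate face.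

Step 5
Reactants: 8 (2S,3S)-3-(furan-2-yl)-2,3-dimethylpent-4-enoic acid
Product: 10 (2S,3S)-3-(furan-2-yl)-N-methoxy-N,2,3-trimethylpent-4-enamide, via acyl imidazole 9 (not isolated)
Conditions: CDI, CH2Cl2, rt; then MeNH(OMe)·HCl, rt
Reagents that add atoms: N,O-dimethylhydroxylamine hydrochloride, CNOC.Cl
Why: Amide formation through the acyl imidazole; neutral activation avoids acid chloride conditions that could acylate the furan and keeps the α-stereocentre.

Step 6
Reactants: 10 (2S,3S)-3-(furan-2-yl)-N-methoxy-N,2,3-trimethylpent-4-enamide
Product: 12 (2S,3S)-3-(furan-2-yl)-5-hydroxy-N-methoxy-N,2,3-trimethylpentanamide, via alkylborane 11 (not isolated)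
Conditions: 9-BBN, THF, 0 °C → rt; then NaOH, H2O2, 0 °C
Reagents that add atoms: hydrogen peroxide, OO
Why: Anti-Markovnikov hydroboration–oxidation; 9-BBN adds to the monosubstituted alkene much faster than to the furan or the hindered amide.

Step 7
Reactants: 12 (2S,3S)-3-(furan-2-yl)-5-hydroxy-N-methoxy-N,2,3-trimethylpentanamide
Product: 14 (3S,4S)-3-(furan-2-yl)-5-[methoxy(methyl)amino]-3,4-dimethyl-5-oxopentanoic acid, via aldehyde 13 (not isolated)
Conditions: TEMPO (cat.), PhI(OAc)2, MeCN–H2O, rt
Reagents that add atoms: water, O
Why: Oxoammonium oxidation of the primary alcohol to the aldehyde, whose hydrate is oxidised on to the acid; the conditions are mild and close to neutral, which a 2-alkylfuran should tolerate.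

Step 8
Reactants: 14 (3S,4S)-3-(furan-2-yl)-5-[methoxy(methyl)amino]-3,4-dimethyl-5-oxopentanoic acid
Product: 15 methyl (3S,4S)-3-(furan-2-yl)-5-[methoxy(methyl)amino]-3,4-dimethyl-5-oxopentanoate
Conditions: MeI, K2CO3, DMF, rt
Reagents that add atoms: iodomethane, CI
Why: SN2 O-alkylation of the carboxylate; no acid is involved and no stereocentre is at risk.

Step 9
Reactants: 15 methyl (3S,4S)-3-(furan-2-yl)-5-[methoxy(methyl)amino]-3,4-dimethyl-5-oxopentanoate
Product: 16 methyl (3S,4S)-3-(furan-2-yl)-3,4-dimethyl-5-oxopentanoate
Conditions: Cp2Zr(H)Cl, THF, rt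
Reagents that add atoms: none
Why: Hydrozirconation of the amide carbonyl gives an adduct that releases the aldehyde only on work-up; the reagent reduces Weinreb amides in the presence of esters and is not basic, so C20 is not epimerised.

Step 10
Reactants: 16 methyl (3S,4S)-3-(furan-2-yl)-3,4-dimethyl-5-oxopentanoate; 17 2-[(trimethylsilyl)methyl]allyl acetate
Product: 18 methyl (3S,4S,5S)-7-[(acetyloxy)methyl]-3-(furan-2-yl)-5-hydroxy-3,4-dimethyloct-7-enoate
Conditions: BF3·OEt2, CH2Cl2, −78 °C; cold NaHCO3
Reagents that add atoms: none
Why: Hosomi–Sakurai allylation through an open transition state; Felkin–Anh addition anti to the quaternary C18 sets C1 as S (hydroxyl syn to the C21 methyl), and the alcohol is silylated at once in step 11 because it could lactonise onto the ester.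

Step 11
Reactants: 18 methyl (3S,4S,5S)-7-[(acetyloxy)methyl]-3-(furan-2-yl)-5-hydroxy-3,4-dimethyloct-7-enoate
Product: 19 methyl (3S,4S,5S)-7-[(acetyloxy)methyl]-3-(furan-2-yl)-3,4-dimethyl-5-[(triethylsilyl)oxy]oct-7-enoate
Conditions: TESOTf, 2,6-lutidine, CH2Cl2, −78 °C
Reagents that add atoms: triethylsilyl trifluoromethanesulfonate, CC[Si](CC)(CC)OS(=O)(=O)C(F)(F)F
Why: Silylation of a hindered secondary alcohol with the silyl triflate and a hindered base; the triethylsilyl group can later be removed without touching lactones.

Step 12
Reactants: 19 methyl (3S,4S,5S)-7-[(acetyloxy)methyl]-3-(furan-2-yl)-3,4-dimethyl-5-[(triethylsilyl)oxy]oct-7-enoate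
Product: 20 methyl (3S,4S,5S)-3-(furan-2-yl)-7-(hydroxymethyl)-3,4-dimethyl-5-[(triethylsilyl)oxy]oct-7-enoate
Conditions: K2CO3 (cat.), MeOH, 0 °C
Reagents that add atoms: none
Why: Transesterification removes the primary allylic acetate; the methyl ester is degenerate in methanol and the hindered secondary silyl ether should survive the short, cold treatment.

Step 13
Reactants: 20 methyl (3S,4S,5S)-3-(furan-2-yl)-7-(hydroxymethyl)-3,4-dimethyl-5-[(triethylsilyl)oxy]oct-7-enoate; 21 acryloyl chloride
Product: 22 methyl (3S,4S,5S)-7-[(acryloyloxy)methyl]-3-(furan-2-yl)-3,4-dimethyl-5-[(triethylsilyl)oxy]oct-7-enoate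
Conditions: i-Pr2NEt, CH2Cl2, −78 → 0 °C
Reagents that add atoms: none
Why: Acylation of the primary allylic alcohol; low temperature and a hindered amine suppress conjugate addition to the acrylate.

Step 14
Reactants: 22 methyl (3S,4S,5S)-7-[(acryloyloxy)methyl]-3-(furan-2-yl)-3,4-dimethyl-5-[(triethylsilyl)oxy]oct-7-enoate
Product: 23 methyl (3S,4S,5S)-3-(furan-2-yl)-3,4-dimethyl-6-(5-oxo-2,5-dihydrofuran-3-yl)-5-[(triethylsilyl)oxy]hexanoate
Conditions: second-generation Grubbs catalyst RuCl2(=CHPh)(H2IMes)(PCy3) (5 mol%), toluene (0.005 M), 80 °C
Reagents that add atoms: none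
Why: Ring-closing metathesis between the acrylate and the 1,1-disubstituted alkene gives the 4-substituted butenolide with loss of ethene; this pairing is well established for β-substituted butenolides and the furan is not a metathesis partner.

Step 15
Reactants: 23 methyl (3S,4S,5S)-3-(furan-2-yl)-3,4-dimethyl-6-(5-oxo-2,5-dihydrofuran-3-yl)-5-[(triethylsilyl)oxy]hexanoate
Product: 26 silyloxy diene bis-lactone, via oxanorbornene lactone 24 (not isolated), via hydroxy dienoate 25 (not isolated)
Conditions: DBU (1 equiv), toluene (0.005 M), 130 °C, sealed tube
Reagents that add atoms: none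
Why: On heating, the furan (C22, C10, C9, C8) should add suprafacially across the butenolide C3=C7 bond in an intramolecular Diels–Alder reaction to give 24 with the new bonds C22–C3 and C8–C7; DBU then removes the exo C7–H next to the lactone carbonyl, the enolate expels the bridging oxygen from C8 (E1cB) to give the C7=C8–C9=C10 dienoate and the C22 alkoxide of 25, and this alkoxide closes onto the C16 methyl ester to give the γ-lactone of 26 with loss of methanol. The closest known reaction type is the intramolecular Diels–Alder reaction of furans followed by base-induced opening of the 7-oxanorbornene to a hydroxycyclohexadiene; the final acyl transfer is an ordinary γ-lactonisation and makes the sequence irreversible, since neither retro-cycloaddition nor oxa-Michael reclosure is open to 26. Ring A is closed by the C22–C3 bond as a six-membered ring across the four-atom tether (fused mode, diene terminus to the nearer dienophile carbon), and ring B is the six-membered ring of the [4+2] process itself (C22, C10, C9, C8, C7, C3). C3 and C22 are set relative to each other by the exo orientation of the tether (C2 syn to the oxygen bridge), which puts the lactone methylene C4 anti to O23 and so gives the trans A/B fusion. Their sense relative to C18 follows from a chair-like tether in which the C21 methyl, the C1 silyloxy group and the C17 ester arm are equatorial and only the C19 methyl is axial; the other chair would carry three axial groups. The step needs exo over endo tether selectivity and π-facial selectivity: the short tether with the fully substituted C18 next to the furan should secure the first, the equatorial substituents on C20 and C1 the second, and the regiochemistry is fixed by the tether. C1 is carried as the S epimer for this reason and is inverted in steps 18 and 19.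

Step 16
Reactants: 26 silyloxy diene bis-lactone; 27 3-iodofuran
Product: 30 silyloxy iodofuryl enoate bis-lactone, via lithium dienolate 28 (not isolated), via deconjugated lactone 29 (not isolated)
Conditions: 27, LiN(i-Pr)2, THF, −78 °C; CuI; then 26, −78 → −20 °C; aq. NH4Cl; then DBU (cat.), CH2Cl2, rt
Reagents that add atoms: none
Why: Gilman-type cuprates add to 2,4-dienoates at the δ-carbon (1,6-addition), here the diene terminus C10; the face of C19 and C4, both axial and 1,3 to C10, is screened, so the furan should enter on the O23 face and end up equatorial (C10 R); α-protonation gives 29 and DBU should return the alkene to conjugation as the trisubstituted C7=C8 enoate.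

Step 17
Reactants: 30 silyloxy iodofuryl enoate bis-lactone
Product: 31 (1S)-hydroxy iodofuryl enoate bis-lactone
Conditions: PPTS, MeOH–CH2Cl2, 0 °C
Reagents that add atoms: none
Why: Acid-catalysed methanolysis of the triethylsilyl ether; the lactones and the halofuran should be stable to pyridinium tosylate at low temperature.

Step 18
Reactants: 31 (1S)-hydroxy iodofuryl enoate bis-lactone
Product: 32 ring A ketone bis-lactone
Conditions: Dess–Martin periodinane, pyridine, CH2Cl2, rt
Reagents that add atoms: none
Why: Oxidation of the secondary alcohol by the hypervalent iodine reagent under buffered conditions; the equatorial C21 methyl next to the new ketone is already the thermodynamic configuration.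

Step 19
Reactants: 32 ring A ketone bis-lactone
Product: 33 (1R)-hydroxy iodofuryl enoate bis-lactone
Conditions: NaBH4, CeCl3·7H2O, MeOH–THF, −40 °C
Reagents that add atoms: none
Why: Luche reduction, selective for the ketone over the enoate and the lactones; axial attack at C1 is blocked by the syn-axial C19 methyl and C4 methylene, so hydride should enter equatorially and give the axial 1R alcohol.

Step 20
Reactants: 33 (1R)-hydroxy iodofuryl enoate bis-lactone
Product: 35 deacetyl target, via arylmagnesium chloride 34 (not isolated)
Conditions: MeMgCl (1 equiv), THF, −40 °C; i-PrMgCl·LiCl (1.1 equiv), −40 → 0 °C; aq. NH4Cl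
Reagents that add atoms: none
Why: Iodine–magnesium exchange on the heteroaryl iodide, which tolerates ester groups at low temperature, then intramolecular acylation of the arylmagnesium by the γ-lactone carbonyl C16 (Parham-type cyclisation); this forms the C15–C16 bond, closes the seven-membered ring C and releases O23, and the ketone should only be set free on work-up.

Step 21
Reactants: 35 deacetyl target
Product: 36 CNP0329797.2
Conditions: Ac2O, DMAP (cat.), pyridine, CH2Cl2, rt
Reagents that add atoms: acetic anhydride, CC(=O)OC(C)=O
Why: Acetylation of the secondary C1 alcohol; the tertiary C22 hydroxyl between two quaternary carbons should not be acylated under these conditions.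

## Compound list

1 | 2-acetylfuran | CC(=O)c1ccco1 | starting material
2 | triethyl phosphonoacetate | CCOC(=O)CP(=O)(OCC)OCC | starting material
3 | ethyl (E)-3-(furan-2-yl)but-2-enoate | CCOC(=O)/C=C(\C)c1ccco1 | intermediate
4 | (E)-3-(furan-2-yl)but-2-en-1-ol | OC/C=C(\C)c1ccco1 | intermediate
5 | propanoyl chloride | CCC(=O)Cl | starting material
6 | (E)-3-(furan-2-yl)but-2-en-1-yl propanoate | CCC(=O)OC/C=C(\C)c1ccco1 | intermediate
7 | boron ketene acetal: O-boryl enolate of 6 with methyl cis to the allyloxy oxygen, boron held in the (4R,5R)-diazaborolidine | C/C=C(\OC/C=C(\C)c1ccco1)OB1N(S(=O)(=O)c2cc(C(F)(F)F)cc(C(F)(F)F)c2)[C@H](c2ccccc2)[C@@H](c2ccccc2)N1S(=O)(=O)c1cc(C(F)(F)F)cc(C(F)(F)F)c1 | intermediate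
8 | (2S,3S)-3-(furan-2-yl)-2,3-dimethylpent-4-enoic acid | o1cccc1[C@@](C)(C=C)[C@H](C)C(=O)O | intermediate
9 | acyl imidazole: (2S,3S)-3-(furan-2-yl)-1-(imidazol-1-yl)-2,3-dimethylpent-4-en-1-one | o1cccc1[C@@](C)(C=C)[C@H](C)C(=O)n1ccnc1 | intermediate
10 | (2S,3S)-3-(furan-2-yl)-N-methoxy-N,2,3-trimethylpent-4-enamide | o1cccc1[C@@](C)(C=C)[C@H](C)C(=O)N(C)OC | intermediate
11 | alkylborane: B-alkyl-9-BBN adduct of 10 at the terminal carbon | o1cccc1[C@@](C)(CCB2C3CCCC2CCC3)[C@H](C)C(=O)N(C)OC | intermediate
12 | (2S,3S)-3-(furan-2-yl)-5-hydroxy-N-methoxy-N,2,3-trimethylpentanamide | o1cccc1[C@@](C)(CCO)[C@H](C)C(=O)N(C)OC | intermediate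
13 | aldehyde: (3S,4S)-3-(furan-2-yl)-5-[methoxy(methyl)amino]-3,4-dimethyl-5-oxopentanal | o1cccc1[C@@](C)(CC=O)[C@H](C)C(=O)N(C)OC | intermediate
14 | (3S,4S)-3-(furan-2-yl)-5-[methoxy(methyl)amino]-3,4-dimethyl-5-oxopentanoic acid | o1cccc1[C@@](C)(CC(=O)O)[C@H](C)C(=O)N(C)OC | intermediate
15 | methyl (3S,4S)-3-(furan-2-yl)-5-[methoxy(methyl)amino]-3,4-dimethyl-5-oxopentanoate | o1cccc1[C@@](C)(CC(=O)OC)[C@H](C)C(=O)N(C)OC | intermediate
16 | methyl (3S,4S)-3-(furan-2-yl)-3,4-dimethyl-5-oxopentanoate | o1cccc1[C@@](C)(CC(=O)OC)[C@H](C)C=O | intermediate
17 | 2-[(trimethylsilyl)methyl]allyl acetate | CC(=O)OCC(=C)C[Si](C)(C)C | starting material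
18 | methyl (3S,4S,5S)-7-[(acetyloxy)methyl]-3-(furan-2-yl)-5-hydroxy-3,4-dimethyloct-7-enoate | o1cccc1[C@@](C)(CC(=O)OC)[C@H](C)[C@@H](O)CC(=C)COC(C)=O | intermediate
19 | methyl (3S,4S,5S)-7-[(acetyloxy)methyl]-3-(furan-2-yl)-3,4-dimethyl-5-[(triethylsilyl)oxy]oct-7-enoate | o1cccc1[C@@](C)(CC(=O)OC)[C@H](C)[C@@H](O[Si](CC)(CC)CC)CC(=C)COC(C)=O | intermediate
20 | methyl (3S,4S,5S)-3-(furan-2-yl)-7-(hydroxymethyl)-3,4-dimethyl-5-[(triethylsilyl)oxy]oct-7-enoate | o1cccc1[C@@](C)(CC(=O)OC)[C@H](C)[C@@H](O[Si](CC)(CC)CC)CC(=C)CO | intermediate
21 | acryloyl chloride | C=CC(=O)Cl | starting material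
22 | methyl (3S,4S,5S)-7-[(acryloyloxy)methyl]-3-(furan-2-yl)-3,4-dimethyl-5-[(triethylsilyl)oxy]oct-7-enoate | o1cccc1[C@@](C)(CC(=O)OC)[C@H](C)[C@@H](O[Si](CC)(CC)CC)CC(=C)COC(=O)C=C | intermediate
23 | methyl (3S,4S,5S)-3-(furan-2-yl)-3,4-dimethyl-6-(5-oxo-2,5-dihydrofuran-3-yl)-5-[(triethylsilyl)oxy]hexanoate | o1cccc1[C@@](C)(CC(=O)OC)[C@H](C)[C@@H](O[Si](CC)(CC)CC)CC1=CC(=O)OC1 | intermediate
24 | oxanorbornene lactone: exo-tether [4+2] adduct of 23; O23 bridges C22 and C8; C2 exo; lactone ring endo; H on C7 exo; C1 OSiEt3; CH2CO2Me on C18 | CC[Si](CC)(CC)O[C@H]1C[C@@]23COC(=O)[C@@H]2[C@@H]4C=C[C@]3(O4)[C@@](C)(CC(=O)OC)[C@@H]1C | intermediate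
25 | hydroxy dienoate: ring-opened 24 with free C22–OH, C7=C8–C9=C10 dienoate lactone and CH2CO2Me on C18; (1S,3S,18S,20S,22S) | CC[Si](CC)(CC)O[C@H]1C[C@@]23COC(=O)C2=CC=C[C@]3(O)[C@@](C)(CC(=O)OC)[C@@H]1C | intermediate
26 | silyloxy diene bis-lactone: 25 with O23 closed onto C16 as a γ-lactone; rings A and B trans-fused; (1S,3S,18S,20S,22S) | CC[Si](CC)(CC)O[C@H]1C[C@@]23COC(=O)C2=CC=C[C@@]34OC(=O)C[C@@]4(C)[C@@H]1C | intermediate
27 | 3-iodofuran | Ic1ccoc1 | starting material
28 | lithium dienolate: C6 enolate (C6=C7, C8=C9) of the 1,6-adduct with 3-iodofuran-2-yl on C10 | [Li+].CC[Si](CC)(CC)O[C@H]1C[C@@]23COC([O-])=C2C=C[C@@H](c5occc5I)[C@@]34OC(=O)C[C@@]4(C)[C@@H]1C | intermediate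
29 | deconjugated lactone: C7-protonated 1,6-adduct with C8=C9 (C7 epimers) | CC[Si](CC)(CC)O[C@H]1C[C@@]23COC(=O)C2C=C[C@@H](c5occc5I)[C@@]34OC(=O)C[C@@]4(C)[C@@H]1C | intermediate
30 | silyloxy iodofuryl enoate bis-lactone: C7=C8 enoate; 3-iodofuran-2-yl on C10 cis to O23; (1S,3S,10R,18S,20S,22S) | CC[Si](CC)(CC)O[C@H]1C[C@@]23COC(=O)C2=CC[C@@H](c5occc5I)[C@@]34OC(=O)C[C@@]4(C)[C@@H]1C | intermediate
31 | (1S)-hydroxy iodofuryl enoate bis-lactone: 30 without the silyl group | O[C@H]1C[C@@]23COC(=O)C2=CC[C@@H](c5occc5I)[C@@]34OC(=O)C[C@@]4(C)[C@@H]1C | intermediate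
32 | ring A ketone bis-lactone: C1 ketone of 31 | O=C1C[C@@]23COC(=O)C2=CC[C@@H](c5occc5I)[C@@]34OC(=O)C[C@@]4(C)[C@@H]1C | intermediate
33 | (1R)-hydroxy iodofuryl enoate bis-lactone: C1 epimer of 31 with axial hydroxyl | O[C@@H]1C[C@@]23COC(=O)C2=CC[C@@H](c5occc5I)[C@@]34OC(=O)C[C@@]4(C)[C@@H]1C | intermediate
34 | arylmagnesium chloride: 33 with MgCl on C15 in place of iodine and the C1 oxygen as O–MgCl | Cl[Mg]O[C@@H]1C[C@@]23COC(=O)C2=CC[C@@H](c5occc5[Mg]Cl)[C@@]34OC(=O)C[C@@]4(C)[C@@H]1C | intermediate
35 | deacetyl target: pentacyclic hydroxy ketone with free C1 (R) and C22 hydroxyls | O[C@@H]1C[C@@]23COC(=O)C2=CC[C@H]2c4occc4C(=O)C[C@@](C)([C@@H]1C)[C@@]23O | intermediate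
36 | CNP0329797.2: (1R,3S,10R,18S,20S,22S)-1-acetoxy compound, atom labels as in the analysis | CC(=O)O[C@@H]1C[C@@]23COC(=O)C2=CC[C@H]2c4occc4C(=O)C[C@@](C)([C@@H]1C)[C@@]23O | target

## Step count and least certain steps

Total step count: 21. Longest linear sequence: 21 steps (1 to 36); 2, 5, 17, 21 and 27 are bought.

Step 15 (key step). The cycloaddition has to join two fully substituted carbons, and it may be slower than base-induced side reactions of 23: γ-deprotonation of the butenolide with alkene migration or loss of triethylsilanol from C1, or Michael closure of the ester enolate onto C3. If 24 reverts faster than it is deprotonated nothing accumulates, and the ring-opened diene is strained, so the drain depends on fast lactonisation. An endo tether would give the cis-fused series. Fallback, from 23 to 26: the furan is brominated at its free α-position C8 (NBS, DMF, 0 °C) to give bromofuran F1. A halogen on the furan makes such cycloadditions faster and less reversible, so heating without base (toluene, 110 °C) should give the isolable bromo adduct F2. DBU at moderate temperature then opens the bridge and the alkoxide lactonises to the bromo diene bis-lactone F3. The vinylic bromide is removed by formate reduction under zerovalent palladium catalysis (Pd(OAc)2, PPh3, HCO2H, Bu3N), which returns to 26.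

Step 16. The bulky heteroaryl cuprate may fail to reach the neopentyl-like C10, may add at C8 (1,4-addition) or may enter from the face of C19 and C4. The alkene may also stay at the deconjugated position, because the conjugated lactone is the more strained isomer. Fallback, from 26 to 30: the lactone carbonyls are complexed with the bulky Lewis acid Al(OC6H3-2,6-Ph2)3 and (3-iodofuran-2-yl)lithium itself is added at −78 °C. The aluminium phenoxide shields C6 and C8 and activates the dienoate, a known way of steering an organolithium to the remote terminus. Work-up and the same DBU treatment return to 30 without any new isolated compound (F0).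

Step 20. Iodine–magnesium exchange on the electron-rich furan may be slower than attack of i-PrMgCl on a lactone carbonyl, or the arylmagnesium may be quenched by proton transfer from C9 before it cyclises. Fallback, from 30 to 35: ring C is closed earlier, on 30, which has no free hydroxyl. Iodine–lithium exchange with t-BuLi at −100 °C outruns carbonyl addition (Parham cyclisation), and attack on the γ-lactone gives the silyl ether hydroxy ketone F4. Removal of the triethylsilyl group (PPTS, MeOH) gives the diol ketone F5 and oxidation (Dess–Martin periodinane) gives the diketone F6. Luche reduction of the ring A ketone, the more electrophilic of the two since the furyl ketone is conjugated and hindered, returns to 35.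

Step 4. The Lewis acidic boron may ionise the furyl-stabilised allylic ester or give a mixture of enolate geometries, which would erode enantiomeric and diastereomeric purity; the sense of induction also has to be confirmed. Fallback, from 6 to 8: the classical Ireland–Claisen rearrangement (LiN(i-Pr)2, Me3SiCl, THF, −78 °C → rt) through the same chair gives the racemic acid F7. Coupling with lithiated (S)-4-benzyloxazolidin-2-one through the pivaloyl mixed anhydride gives the imide F8 and its diastereomer F9, which are separated by chromatography. Hydrolysis of F8 (LiOH, H2O2) returns to 8 and the auxiliary.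

## Further compounds

F1 | step 15 | bromofuran: 23 with bromine on the free furan α-carbon | Brc1ccc(o1)[C@@](C)(CC(=O)OC)[C@H](C)[C@@H](O[Si](CC)(CC)CC)CC1=CC(=O)OC1
F2 | step 15 | bromo adduct: 24 with bromine on the bridgehead C8 | CC[Si](CC)(CC)O[C@H]1C[C@@]23COC(=O)[C@@H]2[C@]4(Br)C=C[C@]3(O4)[C@@](C)(CC(=O)OC)[C@@H]1C
F3 | step 15 | bromo diene bis-lactone: 26 with bromine on C8 | CC[Si](CC)(CC)O[C@H]1C[C@@]23COC(=O)C2=C(Br)C=C[C@@]34OC(=O)C[C@@]4(C)[C@@H]1C
F0 | step 16 | none | none
F4 | step 20 | silyl ether hydroxy ketone: ring C closed, C1 (S) OSiEt3, free C22–OH | CC[Si](CC)(CC)O[C@H]1C[C@@]23COC(=O)C2=CC[C@H]2c4occc4C(=O)C[C@@](C)([C@@H]1C)[C@@]23O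
F5 | step 20 | diol ketone: F4 without the silyl group, C1 (S) | O[C@H]1C[C@@]23COC(=O)C2=CC[C@H]2c4occc4C(=O)C[C@@](C)([C@@H]1C)[C@@]23O
F6 | step 20 | diketone: C1 ketone of F5 | O=C1C[C@@]23COC(=O)C2=CC[C@H]2c4occc4C(=O)C[C@@](C)([C@@H]1C)[C@@]23O
F7 | step 4 | racemic (2S*,3S*)-3-(furan-2-yl)-2,3-dimethylpent-4-enoic acid | o1cccc1[C@@](C)(C=C)[C@H](C)C(=O)O.o1cccc1[C@](C)(C=C)[C@@H](C)C(=O)O
F8 | step 4 | imide: (S)-4-benzyl-3-[(2S,3S)-3-(furan-2-yl)-2,3-dimethylpent-4-enoyl]oxazolidin-2-one | o1cccc1[C@@](C)(C=C)[C@H](C)C(=O)N1[C@@H](Cc2ccccc2)COC1=O
F9 | step 4 | diastereomer: (S)-4-benzyl-3-[(2R,3R)-3-(furan-2-yl)-2,3-dimethylpent-4-enoyl]oxazolidin-2-one | o1cccc1[C@](C)(C=C)[C@@H](C)C(=O)N1[C@@H](Cc2ccccc2)COC1=O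
A1 | alternative 1 | tricyclic dienyl propiolate: rings A and C with the furan, diene C9H2=C10–C22=C3, propiolate ester on the C4 oxygen | CC(=O)O[C@@H]1CC(COC(=O)C#C)=C2C(=C)c3occc3C(=O)C[C@@]2(C)[C@@H]1C
A2 | alternative 1 | pentacyclic cyclohexa-1,4-diene lactone | CC(=O)O[C@@H]1C[C@@]23COC(=O)C2=CCC2=C3[C@](C)([C@@H]1C)CC(=O)c1ccoc12
A3 | alternative 2 | (S)-4-[(tert-butyldimethylsilyl)oxy]-2-methylcyclohex-2-en-1-one | O=C1CC[C@H](O[Si](C)(C)C(C)(C)C)C=C1C
A4 | alternative 2 | lithium dimethylcuprate | [Li+].C[Cu-]C
A5 | alternative 2 | 3-(3-bromoprop-1-en-2-yl)furan | BrCC(=C)c1ccoc1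
A6 | alternative 2 | 2,2,3-trisubstituted cyclohexanone carrying the furan fragment | O=C1CC[C@H](O[Si](C)(C)C(C)(C)C)[C@@H](C)[C@]1(C)CC(=C)c1ccoc1
A7 | alternative 3 | neopentyl iodide: rings A and B with lactone, C17 iodide, 3-bromofuran-2-yl on C10, O23 trimethylsilyl ether | CC(=O)O[C@@H]1C[C@@]23COC(=O)C2=CC[C@@H](c4occc4Br)[C@]3(O[Si](C)(C)C)[C@@](C)(CI)[C@@H]1C
A8 | alternative 3 | carbon monoxide | [C-]#[O+]
A9 | alternative 3 | target as its tertiary trimethylsilyl ether | CC(=O)O[C@@H]1C[C@@]23COC(=O)C2=CC[C@H]2c4occc4C(=O)C[C@@](C)([C@@H]1C)[C@@]23O[Si](C)(C)C
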